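Amounts first: in the runs below, each Q lost shows up as D or as something beyond D, and we want D in the flask at 2.0 min.

| setting | oak | larch | birch | flask |
|---|---|---|---|---|
| Q | 0.70 M | 0.70 M | 1.4 M | 0.70 M |
| G | 0.94 M | 2.1 M | 1.4 M | 1.40 M |
| remark | run made earlier | run made earlier | run made earlier |  |
| time |  |  |  | 2.0 min |

- oak (time / min: D / %, Q / %): 0.200: 8.0, 90.0; 0.333: 10.3, 85.4; 0.667: 15.5, 74.2; 1.33: 19.3, 64.8; 2.50: 18.4, 56.3
- larch (time / min: D / %, Q / %): 0.500: 19.2, 61.1; 1.00: 15.6, 42.9; 1.33: 15.9, 37.2; 2.00: 12.9, 28.3; 2.50: 11.0, 25.7
- birch (time / min: D / %, Q / %): 0.200: 10.9, 86.1; 0.333: 13.7, 79.7; 0.667: 17.2, 68.5; 1.33: 18.4, 59.7; 2.50: 18.5, 54.5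

(scatter of a reading: 0.5 percentage points)

- equivalents of G to Q, everything else as given, that leave most D at 2.0 min
- the amount of D then, in percent of the Q charged
- the amount of D with the amounts as given



We build the flask up one process at a time. Let x be the fraction of charged Q left. With Q + G → D alone, and G held at its charge, we scale the first oak reading by G times time. That gives x = 20.8%, so D is 79.2%.

Now let D take G as well. Both steps use G, so G cancels from the ratio of their rates, and D becomes a function of x. If D reacts 3 times as fast as Q (a selectivity factor), theory gives D = 0.5(x minus its cube). We freeze the prefactor and read it from oak and larch as the curve height h, 0.487. At that x, D drops to 9.71%.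

Last comes the slowing of Q that the readings show. Oak interpolates to 59.9% Q at 2.0 min, and larch read 28.3%. Interpolating ln x in charged G puts the flask at x = 44.5%, so our D is 17.4%. The curve peaks at x = 57.7%, with D 18.8%. By the same interpolation that needs 1.43 equiv.

The forecast says 17.2%, and 19% at 1.35 equiv, where our reckoning gave 1.43 equiv. Its ground: “D depends only on the Q left”.

The flask gives 17.3%, and 18.8% at 1.34 equiv.

    G + D → E (k = 0.0230 /M/s)
    G ⇌ X (K = 22.0, k = 0.00540 /s)
    G + D → Z (k = 0.00720 /M/s)
    G + Z ⇌ L (K = 1.80 /M, k = 0.0230 /M/s)
    Q + G → D (k = 0.00970 /M/s)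

Putting the flask's computed Q, 44.7%, into our curve gives 17.4%. The curve rests on the steps that use D, G + D → E and G + D → Z. In the run without the loss of G + D to E, the flask holds 40.9% D, not 17.3%, so this loss is the largest single effect holding D down, though not the main reason. In a neighbouring flask with 0.17 M Q and G as in the flask, the computed Q left at 2.00 min is 33.8%, so h gives 14.6%; the computed D there is 14.4%.

All runs were generated by integration with constants of no real substance.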